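The polyene is attached last at C7=C8, so the problem reduces to a C10 ε-ring building block. Its six-membered ring is opened at the C4=C5 alkene. That bond is trisubstituted, out of conjugation, and sits between the C3 carbinol and the C6 stereocentre. A C3 vinyl carbinol and a C6 isopropenyl group, linked through the C1 gem-dimethyl carbon, give exactly this pattern on ring-closing metathesis. One operation closes the ring and places the alkene by connectivity alone, without touching either stereocentre. The precursor is an acyclic octa-1,7-diene. Its C6 centre comes from an enantioselective boron Ireland–Claisen rearrangement and its C3 centre from a catalytic asymmetric vinylzinc addition.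

Key step: step 9

Numbering remark: carotenoid numbering is used throughout (C1 gem-dimethyl carbon, C2 methylene, C3 carbinol, C4=C5 ring alkene, C6 ring stereocentre, C7 its exocyclic carbon). The target is the 3,6-cis (3S,6R) isomer.

Assumption: the (S,S)-configured boron controller is taken to give the (S)-acid. The sense of induction for this particular ester must be confirmed on the first batch, and the equally accessible (R,R)-controller is used if the opposite antipode is found.

Step 1
Reactants: 1 prenol (3-methylbut-2-en-1-ol); 2 3-methylbut-3-enoic acid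
Product: 3 prenyl 3-methylbut-3-enoate
Conditions: DCC (1.1 equiv), DMAP (5 mol %), CH2Cl2, 0 °C → rt
Reagents that add atoms: none
Why: Steglich esterification joins the acid and the primary allylic alcohol under nearly neutral conditions, and the small DMAP charge at 0 °C keeps the β,γ-alkene of the acid part from moving into conjugation.

Step 2
Reactants: 3 prenyl 3-methylbut-3-enoate
Product: 6 (2S)-3,3-dimethyl-2-(prop-1-en-2-yl)pent-4-enoic acid, via boron ketene acetal 4 (not isolated), via acyloxyborane 5 (not isolated)
Conditions: (S,S)-N,N'-(1,2-diphenylethane-1,2-diyl)bis[3,5-bis(trifluoromethyl)benzenesulfonamide], BBr3, CH2Cl2, rt, then evaporation (B-bromodiazaborolidine); 3, i-Pr2NEt, CH2Cl2, −78 °C, then −20 °C → 4 °C; aq. work-up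
Reagents that add atoms: none
Why: Enantioselective boron-mediated Ireland–Claisen rearrangement, a known reaction of 3-methylbut-3-enoates of trisubstituted allylic alcohols: soft enolisation of the doubly activated CH2 gives one ketene acetal geometry, the chair [3,3] shift forges C6–C1 together with the gem-dimethyl carbon, and the C2-symmetric diazaborolidine on boron shields one enolate face so that C6 is set as S (the later 6R).

Step 3
Reactants: 6 (2S)-3,3-dimethyl-2-(prop-1-en-2-yl)pent-4-enoic acid
Product: 7 (2S)-3,3-dimethyl-2-(prop-1-en-2-yl)pent-4-en-1-ol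
Conditions: LiAlH4, Et2O, 0 °C → rt; aq. NaOH work-up
Reagents that add atoms: none
Why: LiAlH4 reduction of the acid proceeds through the non-enolisable carboxylate, so C6 keeps its configuration and both isolated alkenes are inert.

Step 4
Reactants: 7 (2S)-3,3-dimethyl-2-(prop-1-en-2-yl)pent-4-en-1-ol
Product: 8 4-methoxybenzyl (PMB) ether of 7, (S) at C6
Conditions: NaH, 4-methoxybenzyl chloride, Bu4NI (cat.), THF–DMF, 0 °C → rt
Reagents that add atoms: 4-methoxybenzyl chloride, COc1ccc(CCl)cc1
Why: Williamson ether synthesis on the primary alkoxide, run at or below room temperature where the crowded hexa-1,5-diene has no chance of thermal Cope rearrangement.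

Step 5
Reactants: 8 PMB ether of 7
Product: 10 (4S)-4-[(4-methoxybenzyloxy)methyl]-3,3,5-trimethylhex-5-en-1-ol, via catechol boronate 9 (not isolated)
Conditions: catecholborane (1.2 equiv), RhCl(PPh3)3 (3 mol %), THF, 0 °C → rt; then NaOH, 30 % H2O2, 0 °C
Reagents that add atoms: hydrogen peroxide, OO
Why: RhCl(PPh3)3-catalysed hydroboration followed by peroxide oxidation: coordination and insertion at the Rh–H intermediate discriminate far more sharply between a monosubstituted and a crowded 1,1-disubstituted alkene than dialkylboranes do, so only the vinyl group reacts, with boron at the terminal C3 because quaternary C1 blocks the branched mode, whereas an aldehyde-selective Wacker shortcut is avoided because divalent palladium catalyses the Cope rearrangement of just such 2-methylhexa-1,5-dienes.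

Step 6
Reactants: 10 (4S)-4-[(4-methoxybenzyloxy)methyl]-3,3,5-trimethylhex-5-en-1-ol
Product: 11 (4S)-4-[(4-methoxybenzyloxy)methyl]-3,3,5-trimethylhex-5-enal
Conditions: TEMPO (10 mol %), PhI(OAc)2, CH2Cl2, rt
Reagents that add atoms: none
Why: Oxoammonium (TEMPO) oxidation stops cleanly at the aldehyde and introduces no Lewis acid that could start a carbonyl-ene closure onto the isopropenyl group, while the PMB ether and the alkene are untouched.

Step 7
Reactants: 11 (4S)-4-[(4-methoxybenzyloxy)methyl]-3,3,5-trimethylhex-5-enal; 12 vinylmagnesium bromide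
Product: 14 (3S,6S)-6-[(4-methoxybenzyloxy)methyl]-5,5,7-trimethylocta-1,7-dien-3-ol, via divinylzinc 13 (not isolated)
Conditions: 12, ZnCl2, Et2O–THF, 0 °C → rt, 1,4-dioxane, filtration under Ar (halide-free 13); (+)-DAIB [(2R)-3-exo-(dimethylamino)isoborneol, 10 mol %], toluene, 0 °C, then 11; aq. work-up
Reagents that add atoms: none
Why: Amino-alcohol-catalysed asymmetric alkenylzinc addition: the zinc alkoxide of (+)-DAIB assembles aldehyde and divinylzinc in a bimetallic cyclic transition state and passes the vinyl group to the Re face, which corresponds to 3S (the antipodal ligand is established to attack the Si face), halide-free 13 suppresses the uncatalysed pathway and Lewis-acid ene cyclisation, and any 3R product is a diastereomer removable by chromatography.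

Step 8
Reactants: 14 (3S,6S)-6-[(4-methoxybenzyloxy)methyl]-5,5,7-trimethylocta-1,7-dien-3-ol
Product: 15 tert-butyldimethylsilyl (TBS) ether of 14, the acyclic (3S,6S) octa-1,7-diene
Conditions: TBSCl, imidazole, DMF, rt
Reagents that add atoms: tert-butyldimethylsilyl chloride, CC(C)(C)[Si](C)(C)Cl
Why: Imidazole-promoted silylation touches only the O–H bond, so 3S is retained, and the TBS ether withstands every later step up to the final fluoride treatment.

Step 9
Reactants: 15 TBS ether of 14
Product: 16 tert-butyl({(1S,4R)-4-[(4-methoxybenzyloxy)methyl]-3,5,5-trimethylcyclohex-2-en-1-yl}oxy)dimethylsilane (3S,6R in carotenoid numbering, 3,6-cis)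
Conditions: second-generation Grubbs catalyst (H2IMes)(PCy3)Cl2Ru=CHPh (5 mol %), 1,4-benzoquinone (10 mol %), toluene (0.005 M), 80 °C, Ar sparge
Reagents that add atoms: none
Why: Ring-closing olefin metathesis by the metallacyclobutane mechanism: the benzylidene of the catalyst first exchanges with the unhindered monosubstituted C3 vinyl group, the resulting C4 alkylidene adds [2+2] across the tethered C5 isopropenyl alkene, and cycloreversion releases the ring with C4=C5 and, after turnover, ethene. The closest known reaction type is the closure of octa-1,7-dienes bearing one 1,1-disubstituted alkene to trisubstituted cyclohexenes with catalysts of the (H2IMes)(PCy3)Cl2Ru=CHPh type. The single ring (C1–C6) is closed as a six-membered carbocycle with the new alkene endocyclic, the two terminal CH2 groups being the only atoms lost. No stereocentre is formed, and C3 and C6 pass through unchanged because the medium is neutral and the C3–O, C3–H and C6–H bonds take no part; the C6 label merely changes from S to R because C5 now outranks C1. The selectivity required is cyclisation over vinyl–vinyl dimerisation and over Ru–H mediated alkene migration, and it is secured by Thorpe–Ingold compression at C1, by the inability of the isopropenyl group to homocouple, by high dilution with ethene removal and by the benzoquinone additive. Regiochemistry is not an issue, since the double bond can arise only between the two carbons that carried the CH2 termini, whereas a dehydration route would have to fight the pull toward the tetrasubstituted C5=C6 position.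

Step 10
Reactants: 16 protected ε-ring building block
Product: 17 [(1R,4S)-4-(tert-butyldimethylsilyloxy)-2,6,6-trimethylcyclohex-2-en-1-yl]methanol
Conditions: DDQ, CH2Cl2–pH 7 buffer (10:1), 0 °C
Reagents that add atoms: none
Why: Oxidative cleavage of the PMB ether by DDQ (hydride abstraction at the electron-rich benzylic carbon, then hydrolysis) is fast at 0 °C under buffered conditions, which spare the allylic silyl ether and the ring alkene.

Step 11
Reactants: 17 [(1R,4S)-4-(tert-butyldimethylsilyloxy)-2,6,6-trimethylcyclohex-2-en-1-yl]methanol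
Product: 18 5-({[(1R,4S)-4-(tert-butyldimethylsilyloxy)-2,6,6-trimethylcyclohex-2-en-1-yl]methyl}sulfanyl)-1-phenyl-1H-tetrazole
Conditions: 1-phenyl-1H-tetrazole-5-thiol, PPh3, DIAD, THF, 0 °C → rt
Reagents that add atoms: 1-phenyl-1H-tetrazole-5-thiol, Sc1nnnn1-c1ccccc1
Why: Mitsunobu reaction with the acidic heteroaryl thiol displaces the activated primary C7 oxygen in an SN2 sense, so no stereocentre is involved and the neighbouring C6 is not disturbed.

Step 12
Reactants: 18 phenyltetrazolyl thioether
Product: 19 5-({[(1R,4S)-4-(tert-butyldimethylsilyloxy)-2,6,6-trimethylcyclohex-2-en-1-yl]methyl}sulfonyl)-1-phenyl-1H-tetrazole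
Conditions: (NH4)6Mo7O24·4H2O (15 mol %), 30 % H2O2, EtOH, 0 °C → rt
Reagents that add atoms: hydrogen peroxide, OO
Why: (NH4)6Mo7O24-catalysed peroxide oxidation takes the sulfide through the sulfoxide to the sulfone and, unlike a peracid, leaves the hindered trisubstituted C4=C5 alkene unepoxidised.

Step 13
Reactants: 19 phenyltetrazolyl sulfone; 20 crocetin dialdehyde (all-E 8,8'-diapocarotene-8,8'-dial)
Product: 23 (3S,6R)-3-(tert-butyldimethylsilyloxy)-8'-apo-ε-caroten-8'-al (all-E), via potassium sulfonyl carbanion 21 (not isolated), via alkoxide adduct 22 (not isolated)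
Conditions: 19, KN(SiMe3)2 (1.0 equiv), THF, −78 °C; cannulated into 20 (3 equiv), dilute THF, −78 °C → rt, dark, Ar; aq. work-up, excess 20 recovered
Reagents that add atoms: none
Why: Julia–Kocienski olefination: carbanion 21 adds to one formyl group of 20, and Smiles transfer of the tetrazole followed by loss of SO2 and the tetrazololate creates C7=C8, E geometry being favoured by the potassium/phenyltetrazolyl pairing, by the conjugated aldehyde and by the clash between ring and C9 methyl in the Z form, while inverse addition to excess 20 protects the second formyl group and one equivalent of base at low temperature leaves the doubly allylic C6–H alone.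

Step 14
Reactants: 23 (3S,6R)-3-(tert-butyldimethylsilyloxy)-8'-apo-ε-caroten-8'-al
Product: 24 (3S,6R)-3-hydroxy-8'-apo-ε-caroten-8'-al (all-E), CNP0265614.2
Conditions: Bu4NF, AcOH (1:1), THF, 0 °C → rt, dark
Reagents that add atoms: none
Why: Fluoride-induced desilylation buffered with AcOH cleaves only Si–O, so 3S is retained, and it avoids both the acid that would ionise the allylic C3–O bond and the strong base that could shift C4=C5 into conjugation with the polyene.

Compound list
1 | prenol (3-methylbut-2-en-1-ol) | CC(C)=CCO | starting material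
2 | 3-methylbut-3-enoic acid | C=C(C)CC(=O)O | starting material
3 | prenyl 3-methylbut-3-enoate | C=C(C)CC(=O)OCC=C(C)C | intermediate
4 | (E)-boron ketene acetal of 3 (isopropenyl cis to O–B), boron held in the (4S,5S)-1,3-bis[3,5-bis(trifluoromethyl)phenylsulfonyl]-4,5-diphenyl-1,3,2-diazaborolidine ring | C=C(C)/C=C(/OCC=C(C)C)OB1N(S(=O)(=O)c2cc(C(F)(F)F)cc(C(F)(F)F)c2)[C@@H](c2ccccc2)[C@H](c2ccccc2)N1S(=O)(=O)c1cc(C(F)(F)F)cc(C(F)(F)F)c1 | intermediate
5 | acyloxyborane of the (S)-acid with the same (4S,5S)-diazaborolidine | C=C(C)[C@H](C(=O)OB1N(S(=O)(=O)c2cc(C(F)(F)F)cc(C(F)(F)F)c2)[C@@H](c2ccccc2)[C@H](c2ccccc2)N1S(=O)(=O)c1cc(C(F)(F)F)cc(C(F)(F)F)c1)C(C)(C)C=C | intermediate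
6 | (2S)-3,3-dimethyl-2-(prop-1-en-2-yl)pent-4-enoic acid | C=C(C)[C@H](C(=O)O)C(C)(C)C=C | intermediate
7 | (2S)-3,3-dimethyl-2-(prop-1-en-2-yl)pent-4-en-1-ol | C=C(C)[C@H](CO)C(C)(C)C=C | intermediate
8 | 4-methoxybenzyl ether of 7 | C=C(C)[C@H](COCc1ccc(OC)cc1)C(C)(C)C=C | intermediate
9 | 2-alkyl-1,3,2-benzodioxaborole (catechol boronate at C3) | C=C(C)[C@H](COCc1ccc(OC)cc1)C(C)(C)CCB1Oc2ccccc2O1 | intermediate
10 | (4S)-4-[(4-methoxybenzyloxy)methyl]-3,3,5-trimethylhex-5-en-1-ol | C=C(C)[C@H](COCc1ccc(OC)cc1)C(C)(C)CCO | intermediate
11 | (4S)-4-[(4-methoxybenzyloxy)methyl]-3,3,5-trimethylhex-5-enal | C=C(C)[C@H](COCc1ccc(OC)cc1)C(C)(C)CC=O | intermediate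
12 | vinylmagnesium bromide | C=C[Mg]Br | starting material
13 | divinylzinc | C=C[Zn]C=C | intermediate
14 | (3S,6S)-6-[(4-methoxybenzyloxy)methyl]-5,5,7-trimethylocta-1,7-dien-3-ol | C=C(C)[C@H](COCc1ccc(OC)cc1)C(C)(C)C[C@H](O)C=C | intermediate
15 | TBS ether of 14, (3S,6S) acyclic diene | C=C(C)[C@H](COCc1ccc(OC)cc1)C(C)(C)C[C@H](O[Si](C)(C)C(C)(C)C)C=C | intermediate
16 | tert-butyl({(1S,4R)-4-[(4-methoxybenzyloxy)methyl]-3,5,5-trimethylcyclohex-2-en-1-yl}oxy)dimethylsilane | CC1=C[C@@H](O[Si](C)(C)C(C)(C)C)CC(C)(C)[C@H]1COCc1ccc(OC)cc1 | intermediate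
17 | [(1R,4S)-4-(tert-butyldimethylsilyloxy)-2,6,6-trimethylcyclohex-2-en-1-yl]methanol | CC1=C[C@@H](O[Si](C)(C)C(C)(C)C)CC(C)(C)[C@H]1CO | intermediate
18 | 1-phenyl-1H-tetrazol-5-yl thioether of 17 | CC1=C[C@@H](O[Si](C)(C)C(C)(C)C)CC(C)(C)[C@H]1CSc1nnnn1-c1ccccc1 | intermediate
19 | 1-phenyl-1H-tetrazol-5-yl sulfone | CC1=C[C@@H](O[Si](C)(C)C(C)(C)C)CC(C)(C)[C@H]1CS(=O)(=O)c1nnnn1-c1ccccc1 | intermediate
20 | crocetin dialdehyde | O=C/C(C)=C/C=C/C(C)=C/C=C/C=C(C)/C=C/C=C(\C)C=O | starting material
21 | potassium salt of 19 metalated at C7 | CC1=C[C@@H](O[Si](C)(C)C(C)(C)C)CC(C)(C)[C@H]1[CH-]S(=O)(=O)c1nnnn1-c1ccccc1.[K+] | intermediate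
22 | potassium β-alkoxy sulfone adduct (C7 and C8 not defined) | CC1=C[C@@H](O[Si](C)(C)C(C)(C)C)CC(C)(C)[C@H]1C(C([O-])/C(C)=C/C=C/C(C)=C/C=C/C=C(C)/C=C/C=C(\C)C=O)S(=O)(=O)c1nnnn1-c1ccccc1.[K+] | intermediate
23 | (3S,6R)-3-(tert-butyldimethylsilyloxy)-8'-apo-ε-caroten-8'-al | CC1=C[C@@H](O[Si](C)(C)C(C)(C)C)CC(C)(C)[C@H]1/C=C/C(C)=C/C=C/C(C)=C/C=C/C=C(C)/C=C/C=C(\C)C=O | intermediate
24 | (3S,6R)-3-hydroxy-8'-apo-ε-caroten-8'-al | CC1=C[C@@H](O)CC(C)(C)[C@H]1/C=C/C(C)=C/C=C/C(C)=C/C=C/C=C(C)/C=C/C=C(\C)C=O | target

Total step count: 14. Longest linear sequence: 14 steps (from 1 and 2 to 24).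

The three steps chosen are those whose failure would stop the route. Steps 5 and 7 may lose material through imperfect selectivity, but their side products are separable.

Step 2. Facial discrimination in the boron enolate rearrangement may be insufficient or of the unexpected sense. Enolisation may give mixed geometry, or the β,γ-alkene may drift into conjugation before enolisation.
- The fallback sets out from 3 and returns at 6. It replaces reagent control by covalent resolution.
- Ester 3 is enolised with LiN(i-Pr)2 in THF at −78 °C and trapped with Me3SiCl as the trimethylsilyl ketene acetal F1.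
- On warming, this rearranges to the racemic trimethylsilyl ester F2, and hydrolytic work-up gives the racemic acid F3.
- Oxalyl chloride with catalytic DMF converts it into the racemic acid chloride F4.
- This acylates (S)-4-benzyloxazolidin-2-one (lithiated with n-BuLi) to the (2S)-acyl imide F5 and the (2R)-acyl imide F6.
- The two diastereomers are separated by chromatography or crystallisation and assigned by X-ray analysis.
- LiOH/H2O2 then cleaves F5 at the exocyclic carbonyl to 6 with recovery of the auxiliary.

Step 9. Alkylidene exchange at the vinyl group may be slowed by the bulky neighbouring silyloxy substituent, and capture by the hindered isopropenyl alkene may be sluggish. Intermolecular coupling, catalyst decay or alkene migration could then outrun ring closure.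
- The fallback sets out from 14 and returns at 16. It inverts the order of protection and cyclisation.
- The free allylic alcohol 14 is small at C3, and a free allylic hydroxy group is known to accelerate metathesis at the adjacent vinyl group.
- It is treated with (H2IMes)(PCy3)Cl2Ru=CHPh and 1,4-benzoquinone in dilute CH2Cl2 at 40 °C.
- This should give the ring allylic alcohol (1S,4R)-4-[(4-methoxybenzyloxy)methyl]-3,5,5-trimethylcyclohex-2-en-1-ol F7.
- Silylation with TBSCl and imidazole then gives 16.

Step 13. The hindered carbanion may add slowly to a sparingly soluble, weakly electrophilic polyenal. A second olefination may occur at the remaining formyl group, or E selectivity may erode on warming.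
- The fallback sets out from 20 (with 19 as before) and returns at 23. It replaces statistical control by prior desymmetrisation.
- Dialdehyde 20 is treated with one equivalent of trimethyl orthoformate and catalytic PPTS in MeOH–CH2Cl2.
- The more soluble crocetin dialdehyde mono(dimethyl acetal) F8 is separated, and the remaining material is recycled by hydrolysis.
- Carbanion 21 is then combined with a slight excess of F8 to give the TBS-protected apocarotenal dimethyl acetal F9.
- Its vinylogously activated acetal is hydrolysed with PPTS in wet acetone at room temperature, conditions the TBS ether tolerates, to give 23.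

Further compounds
F1 | step 2 | trimethylsilyl ketene acetal of 3 (geometry not defined) | C=C(C)C=C(OCC=C(C)C)O[Si](C)(C)C
F2 | step 2 | racemic trimethylsilyl 3,3-dimethyl-2-(prop-1-en-2-yl)pent-4-enoate | C=C(C)C(C(=O)O[Si](C)(C)C)C(C)(C)C=C
F3 | step 2 | racemic 3,3-dimethyl-2-(prop-1-en-2-yl)pent-4-enoic acid | C=C(C)C(C(=O)O)C(C)(C)C=C
F4 | step 2 | racemic 3,3-dimethyl-2-(prop-1-en-2-yl)pent-4-enoyl chloride | C=C(C)C(C(=O)Cl)C(C)(C)C=C
F5 | step 2 | (4S)-4-benzyl-3-[(2S)-3,3-dimethyl-2-(prop-1-en-2-yl)pent-4-enoyl]oxazolidin-2-one | O=C1OC[C@H](Cc2ccccc2)N1C(=O)[C@@H](C(C)=C)C(C)(C)C=C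
F6 | step 2 | (4S)-4-benzyl-3-[(2R)-3,3-dimethyl-2-(prop-1-en-2-yl)pent-4-enoyl]oxazolidin-2-one | O=C1OC[C@H](Cc2ccccc2)N1C(=O)[C@H](C(C)=C)C(C)(C)C=C
F7 | step 9 | (1S,4R)-4-[(4-methoxybenzyloxy)methyl]-3,5,5-trimethylcyclohex-2-en-1-ol | CC1=C[C@@H](O)CC(C)(C)[C@H]1COCc1ccc(OC)cc1
F8 | step 13 | crocetin dialdehyde mono(dimethyl acetal) | O=C/C(C)=C/C=C/C(C)=C/C=C/C=C(C)/C=C/C=C(\C)C(OC)OC
F9 | step 13 | (3S,6R)-3-(tert-butyldimethylsilyloxy)-8'-apo-ε-caroten-8'-al dimethyl acetal | CC1=C[C@@H](O[Si](C)(C)C(C)(C)C)CC(C)(C)[C@H]1/C=C/C(C)=C/C=C/C(C)=C/C=C/C=C(C)/C=C/C=C(\C)C(OC)OC
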